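By 10.0 h at 25 °C, the oak flask shows product at 79.3% of the substrate charged. At 40.0 h it shows 80.8%, with 20.9% of the substrate still there, and each reading scatters by 1 percentage point. So you are looking at a flask that has stopped with substrate in it.

in all of them: coupling partner 0.416 M

| run | substrate | free catalyst | temperature | remark | time |
|---|---|---|---|---|---|
| oak | 0.52 M | 1 mM | 25 °C | the very flask that is asked about, followed so far |  |
| alder | 0.35 M | 1 mM | 20 °C | run made earlier |  |
| flask | 0.52 M | 1.0 mM | 25 °C |  | 40 h |

| run | time / h | product / % | substrate / % |
|---|---|---|---|
| oak | 10.0 | 79.3 | 21.4 |
| oak | 20.0 | 80.2 | 20.3 |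
| oak | 30.0 | 80.7 | 18.7 |
| oak | 40.0 | 80.8 | 20.9 |
| alder | 1.33 | 60.3 | 37.6 |
| alder | 3.00 | 91.7 | 7.9 |
| alder | 4.00 | 95.8 | 4.1 |
| alder | 6.00 | 98.8 | 0 |

(readings scatter by 1 percentage point)

- removed product is counted in
- on the list of suspects stand: coupling partner + free catalyst -> catalyst intermediate A; substrate + catalyst intermediate A -> catalyst intermediate B; catalyst intermediate B -> catalyst intermediate C; catalyst intermediate C -> free catalyst + product; coupling partner + catalyst intermediate A <-> idle complex
- additions bring no volume worth counting

- gamma: at 40 h take out 90% of the product then present, then wait 40 h
- beta: at 40 h raise the temperature by 20 K, then wait 40 h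
- alpha: at 40 h add free catalyst, 100% of the amount charged, then wait 40 h
- theta: at 40 h add coupling partner, 50.0% of the amount charged, then wait 40 h
- zeta: change nothing and wait 40 h more

- product, in percent of the substrate first charged, at 40 h
- the remedy with the largest gain of product, or "none" below 2 percentage points (gamma / beta / alpha / theta / zeta / none)
- product present, with what was taken out counted in, in percent of the substrate first charged, after alpha
- product present, with what was taken out counted in, in percent of the substrate first charged, after zeta

Follow one turn of the suspected round. Free catalyst takes up coupling partner and becomes catalyst intermediate A. That takes up substrate and becomes catalyst intermediate B, then catalyst intermediate C, which releases product and free catalyst. Each product therefore costs one partner and one substrate, and the catalyst, at 0.192% of the substrate charge, can hold hardly any of either.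

So write the balance of the partner, the limiting reagent in oak: partner left, as a fraction of the substrate charge, is the partner charge over the substrate charge, minus the product. That ratio, 80.0% in oak, is the ceiling: the product the partner charge can pay for. In alder it is 119%, above the whole substrate charge, and alder reads 98.8% at 6.00 h.

In the first instants, then, the round begins to turn on both charges. The middle is quick: alder's first reading, taken as a first-order fall of substrate, reads as a pace of 0.735 h⁻¹. Alder ran at 20 °C with less substrate and oak at 25 °C, so this is a rough figure, but it puts oak at its ceiling in about 2.19 h, before oak's first reading at 10.0 h. At the end, the balance leaves 0% of partner, with 20.0% of the substrate unused. Oak's last reading stands 0.8 points above the ceiling, with a scatter of 1 point.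

My reckoning is therefore 80.0% now, and the same after alpha or zeta, since neither brings partner, and gamma and beta bring none either. Theta does: it adds 40.0% of the substrate charge as partner, against 20.0% of substrate left, so I expect a gain of 20 points.

The forecast gives 80% now, 80% after alpha, 80% after zeta and names theta, on the ground that “there is no partner left”.

The flask gives 80.0%, which is the ceiling of 80.0%, with 80.0% after alpha and 80.0% after zeta. Of the remedies, theta gains 20 points, while gamma gains 0 points and beta 0 points.

coupling partner + free catalyst → catalyst intermediate A (k = 76000 M⁻¹ h⁻¹, Ea = 52.0 kJ mol⁻¹); substrate + catalyst intermediate A → catalyst intermediate B (k = 1600 M⁻¹ h⁻¹, Ea = 58.0 kJ mol⁻¹); catalyst intermediate B → catalyst intermediate C (k = 28000 h⁻¹, Ea = 68.0 kJ mol⁻¹); catalyst intermediate C → free catalyst + product (k = 2400 h⁻¹, Ea = 68.0 kJ mol⁻¹); coupling partner + catalyst intermediate A ⇌ idle complex, settled at all times (K = 1.10 M⁻¹, ΔH = 13.0 kJ mol⁻¹); (constants at 25 °C) The using up of the partner is the main reason for the stop: the same run without it reaches 100% against 80.0%. At 4.00 h the flask holds 0% of its partner and >99.9% of its catalyst as free catalyst. A second flask, the same but charged with 0.25 M of partner, has a ceiling of 48.1% and gives 48.1%, with 51.9% of its substrate left.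

The earlier runs and the new flask were generated by integration for an exercise; noise was put on by code.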